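## Structural features

The target (C25H34O3) is built on a bicyclo[2.2.2]oct-2-en-1-one: the bridgeheads C2 (CH) and C5 (quaternary) are joined by the alkene bridge C3=C4 (methyl on C4), the ketone bridge C1(=O)–C10 (C10 quaternary, with a methyl) and the saturated bridge C1′H2–C2′H. A cyclohexane (ring B, C5–C6–C7–C8–C9–C10) is fused on the C5–C10 edge and carries a cis-fused α-methyl-γ-butyrolactone on C6–C7 (O on C6, C11 with methyl C13, carbonyl C12); C2′ bears a 6-methylhepta-1,5-dien-2-yl chain that points away from the alkene bridge. Of the seven stereocentres (C2, C2′, C5, C10, C6, C7, C11), C5 and C10 are vicinal quaternary carbons and C5–C6–C7–C11 are contiguous; the rigid bicycle holds ring B in one chair in which C6–O is axial and syn to the C10 methyl, C7–C11 is equatorial, and the C11 methyl lies on the convex face of the lactone, trans to C8. Fragile points are the epimerisable C11, the lactone (hydrides, strong nucleophiles) and the 1,5-diene of the side chain (acids, electrophiles, radicals, ozone); the C1 ketone, flanked by C10 and a bridgehead, cannot enolise and is very hindered. The real difficulty is the pair of adjacent quaternary centres inside the bridged system and the relay of configuration from the bicycle (C2′, C10) to the ring B/lactone triad. The key step exploits the fact that the ring C1–C2–C2′–C1′–C5–C10 is a carvone ring that already holds the C1 oxygen, the C10 methyl and the C2′ stereocentre, so only the two-carbon bridge C3–C4 has to be laid across C2 and C5, on the face opposite the C2′ substituent.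

## Logic of the disconnections

43 ⇒ 40. The C11–H bond is removed, so that C13 becomes a methylidene carbon. C11 is the only epimerisable centre and its required configuration (methyl trans to C8) is the more stable one, so it needs no control element of its own. The gain is one stereocentre fewer and an α-methylene lactone, the direct product of an allylmetal–aldehyde ring closure. The forward step must deliver hydride 1,4 to the enoate only and equilibrate nothing but C11.

40 ⇒ 37. C6–C7 and the acyl bond C12–O6 are cut, which opens ring B and the lactone together. C6 is a single carbon on quaternary C5 and can be an aldehyde, and C7 is the γ-carbon of a 2-(methoxycarbonyl)allyl unit. Two rings and the C6 and C7 stereocentres are reduced to an open chain on C10. The allylmetal must add to the aldehyde and not to the C1 ketone, through a closed transition state that places C11 equatorial on the forming chair and O6 cis to it.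

37 ⇒ 32 + 8. C7–C11 is cut (the bromomethyl enoate is a transposed Morita–Baylis–Hillman adduct) and C6 goes back to its protected alcohol. The five-carbon lactone precursor shrinks to a C7 aldehyde and 8. C6 must stay masked while C7 is an aldehyde, since a free 1,6-dialdehyde would close by aldol reaction, and the transposition must give the (Z)-bromide.

32 ⇒ 21 (through 30 and 25). The C7 carbonyl is traced to a terminal alkyne, the C4 methyl to the ester carbon, and C3=C4 to the saturated ester by α-selenenylation and elimination. This keeps C4 sp3 with its endo ester until C10 is quaternary, and the alkyne is inert to the base and hydride steps. All functional-group work on the alkene bridge is thus gathered in one block. The hydride steps must come before any other ester is present, and because they also reduce C1, the ketone has to be restored before C7 is unveiled.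

21 ⇒ 15 + 18. The C3′=CH2 bond (methylenation) and the bond between the former methyl carbon and the prenyl CH2 (enolate alkylation) are cut, and the methyl ketone is traced to the isopropenyl group. The side chain is thereby reduced to the substituent supplied by the chiral pool. Ozonolysis is only possible while no other alkene is present, so it must follow C10 alkylation with an alkyne-bearing electrophile directly; only the methyl may enolise, and C2′ must not epimerise.

15 ⇒ 12 + 13. C10–C9 is cut. C10 is α to the C1 ketone and the only enolisable position, so the quaternary centre comes from a tertiary one by alkylation. The electrophile must enter on the face away from the endo ester on C4.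

12 ⇒ 7 + 8. C2–C3 and C4–C5 are cut, which removes the whole C3–C4 bridge. What remains is a monocyclic enone with one stereocentre, and the step builds one ring, two bonds and four stereocentres. It demands α′-deprotonation, addition anti to the C2′ substituent and closure onto a fully substituted β-carbon.

7 ⇒ 1 + 2. The C5–C6 bond is cut and the carbonyl is moved back across the enone (1,3-transposition), so that C5 is the carbonyl carbon of 1. Both pieces are commercial. The nucleophile must add 1,2, and the oxidant must rearrange the tertiary allylic alcohol without harming the acetal. The methoxymethyl ether on C6 is kept because it survives the chromium oxidant, amide bases, ozone, hydrides and the Lewis-acidic methylenation, and can still be removed at −78 °C next to an allylic bromide and the diene.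

## Other disconnections considered

Alternative 1: The cut is C7–C11, with C12 carried as an acetal carbon tied to O6. In the forward step Bu3SnH and an initiator turn the C6 bromoacetal A1 (ring B closed, C7=C8 double bond, side-chain ketone as dioxolane) into a C11 radical, which closes 5-exo-trig onto C7 to give the ethyl lactol ether A2; the C8 radical is reduced, and oxidation of the acetal would give the lactone.
- In its favour: the five-membered tether can reach C7 only from the face of O6, so the cis fusion is enforced by structure, under neutral conditions that leave the hindered ketone and C3=C4 alone.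
- Against it here: A1 presupposes ring B already closed with C6–O axial, i.e. a separate ring closure and separate control at C6. C11 and the acetal carbon form as mixtures, so the same final equilibration is needed. The radical must be generated before the 1,5-diene exists, which forces a ketal-protected acetyl and two enolate steps beside the finished lactone; tin residues must be removed.
- Comparison: structurally it covers only the ring B/lactone end and still needs the bicyclo[2.2.2]octane, most simply by step 3. Mechanistically it replaces the closed polar transition state of step 17 by a radical closure; on the C6/C7 cis relation it is the better plan (enforced instead of transition-state controlled), and on C11 the two are equal. In step economy it is expected to be equal or one to two steps longer, because ring B, acetal, radical closure and oxidation are separate operations and the ketal adds two.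

Alternative 2: The cut is C1–C2 and C5–C10, removing the ketone bridge instead of the C3–C4 bridge. In the forward step the trienyl ester A3, a cyclohexa-1,3-diene whose (E)-enoate hangs on the ester of the C3′ carbinol, cyclises on heating or with Et2AlCl to the lactone-bridged bicyclooctene A4.
- In its favour: C3=C4 with its methyl is present from the start, so steps 8–10 of the chosen route would be unnecessary; on this point it is the better plan. The tether fixes regiochemistry and the diene face, the C10 chain arrives with the dienophile, and no strong base is used.
- Against it here: C1 arrives bearing a carboxyl carbon that must be degraded to the ketone after the lactone is opened. The C10 methyl is still missing. A3 is not a simple carvone derivative and can aromatise or undergo 1,5-hydrogen shifts. The dienophile must bond to the fully substituted terminus C5 through a strained bridged transition state. Ring B would have to be closed from a trisubstituted alkene, leaving an isopropenyl group that still needs regio- and stereocontrolled oxidation to C12.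
- Comparison: it makes the same bicycle but with the wrong oxidation level at C1 and an incomplete C10, whereas step 3 delivers C1 as the ketone and C10 with its methyl. A concerted cycloaddition stands against a stepwise anionic sequence; facial control is judged equal (tether versus adjacent stereocentre). The saving on the alkene bridge is expected to be outweighed by precursor synthesis, C1 degradation and C12 oxidation.

Alternative 3: The cut is C6–C7, with C6 at the acyl level. In the forward step Bu3SnH and an initiator convert the phenyl selenoester A5 into the C6 acyl radical, which adds 6-exo-trig to C7 of the (E)-2-methylpent-2-enoate chain; the C11 radical takes hydrogen to give the diketo ester A6.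
- In its favour: acyl radicals add readily to enoates and are indifferent to the neopentyl position of C6. C7 ends α to a ketone and can settle equatorial. C6 is then set by hydride attack from the open equatorial direction (axial attack is blocked by the C10 methyl), a more predictable element than the transition state of step 17, so on C6 it is equal or better. The enoate needs one Wittig step instead of the two steps 13–14.
- Against it here: an acyl radical on a quaternary carbon can lose CO in competition with cyclisation. Two extra oxidation-level steps (aldehyde to acid to selenoester) and a reduction/lactonisation are needed. C11 is formed without control. The radical step must again precede the diene, hence the ketal.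
- Comparison: like alternative 1 it addresses only the end-game. A tin-mediated radical chain stands against an organochromium addition. It is expected to be about two steps longer than steps 13–17.

Key step: step 3

Assumption: target locants are used for all bicyclic compounds (C13 = methyl carbon on C11, C3′ = side-chain carbon on C2′, "endo" = towards the C1–C10 bridge), and stereocentres that are erased later (carbinol carbons of 4, 26–29 and 33, C10–H of 12, selenium- and ozonide-bearing carbons) are drawn as the expected isomer or left open, since either isomer serves.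

Step 1
Reactants: 1 (R)-carvone; 2 tributyl[(methoxymethoxy)methyl]stannane
Product: 4 (5R)-1-[(methoxymethoxy)methyl]-2-methyl-5-(prop-1-en-2-yl)cyclohex-2-en-1-ol (C1 epimers), via (methoxymethoxy)methyllithium 3 (not isolated)
Conditions: 2, n-BuLi, THF, −78 °C; then 1, −78 °C; aq. NH4Cl
Reagents that add atoms: none
Why: Tin–lithium exchange gives the α-alkoxy organolithium, which adds 1,2 to the enone carbonyl (organolithium addition to a ketone); the new carbinol centre is erased in step 2 and the carvone stereocentre is untouched.

Step 2
Reactants: 4 (5R)-1-[(methoxymethoxy)methyl]-2-methyl-5-(prop-1-en-2-yl)cyclohex-2-en-1-ol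
Product: 7 (5S)-3-[(methoxymethoxy)methyl]-2-methyl-5-(prop-1-en-2-yl)cyclohex-2-en-1-one, via tertiary chlorochromate ester 5 (not isolated), via transposed chlorochromate ester 6 (not isolated)
Conditions: [C5H5NH][CrO3Cl], NaOAc, 4 Å sieves, CH2Cl2, 25 °C
Reagents that add atoms: pyridinium chlorochromate, [O-][Cr](=O)(=O)Cl.c1cc[nH+]cc1
Why: Dauben–Babler oxidative transposition: the tertiary allylic ester of hexavalent chromium shifts [3,3] to the secondary allylic ester, which is oxidised to the β-substituted enone; the buffered reagent spares the acetal and the isopropenyl group, and the descriptor changes from R to S only because the ring priorities swap.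

Step 3
Reactants: 7 (5S)-3-[(methoxymethoxy)methyl]-2-methyl-5-(prop-1-en-2-yl)cyclohex-2-en-1-one; 8 methyl acrylate
Product: 12 bicyclo[2.2.2]octan-1-one endo ester (CO2Me on C4 towards the C1–C10 bridge; CH2OMOM on C5; isopropenyl on C2′ anti to the C3–C4 bridge; C10 with H and CH3), via lithium dienolate 9 (not isolated), via Michael adduct ester enolate 10 (not isolated), via bicyclic lithium enolate 11 (not isolated)
Conditions: LiN(iPr)2, THF, −78 °C; 8, −78 → 25 °C; aq. NH4Cl
Reagents that add atoms: none
Why: LiN(iPr)2 removes an α′-proton at C2 of 7 under kinetic control to give the cross-conjugated dienolate 9, which bonds through C2 to the β-carbon of 8 (the future C3) on the face opposite the neighbouring C2′ isopropenyl group. Lithium bridging between the ester enolate of 10 and the ring carbonyl keeps the chain folded over the enone, and C4 then bonds to C5, so that C2–C3 and C4–C5 are made in one flask and the C1=C10 enolate 11 is protonated to 12 on work-up. The closest known reaction type is the anionic double Michael bicycloannulation of kinetic carvone-type dienolates with acrylates, formally the endo [4+2] adduct of the 2-oxidodiene C2=C1–C10=C5. One ring is closed, C2–C3–C4–C5–C1′–C2′, by an intramolecular Michael addition that is 6-exo-trig with respect to the C5=C10 acceptor; the same bond completes the second six-membered ring through C10 and C1 and hence the bicyclo[2.2.2]octane. C2 is fixed by the anti approach to the adjacent C2′ substituent, C5 follows necessarily because the tethered enolate can reach only the face on which the chain sits, C4 takes the ester endo through the compact lithium-bridged transition state, and C10 is set only by the final protonation and is erased in step 4. The step needs α′- rather than γ-deprotonation (amide base at −78 °C), facial selectivity (secured by the stereocentre directly beside the first bond formed) and a complete second addition onto a β,β-disubstituted enone (secured by intramolecularity and warming).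

Step 4
Reactants: 12 bicyclo[2.2.2]octan-1-one endo ester; 13 3-bromo-1-(trimethylsilyl)prop-1-yne
Product: 15 C10-[3-(trimethylsilyl)prop-2-yn-1-yl] keto ester (new chain on C10 syn to the C1′–C2′ bridge; C10 methyl syn to the C3–C4 bridge), via potassium enolate 14 (not isolated)
Conditions: KN(SiMe3)2, THF, −78 °C; 13, −78 → 0 °C
Reagents that add atoms: none
Why: C2 is a bridgehead, so the ketone gives a single tetrasubstituted enolate at C10, which is alkylated (SN2, propargylic bromide) on the face flanked only by C1′–H, because the other face is covered by the endo ester on C4; this sets C10 with the chain where ring B will be. The silyl cap suppresses SN2′ attack and masks the acetylenic C–H for the later base steps.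

Step 5
Reactants: 15 C10-[3-(trimethylsilyl)prop-2-yn-1-yl] keto ester
Product: 17 C2′ acetyl keto ester (methyl ketone in place of isopropenyl), via secondary ozonide 16 (not isolated)
Conditions: O3, CH2Cl2, −78 °C (Sudan Red 7B end point); PPh3, −78 → 25 °C
Reagents that add atoms: ozone, [O-][O+]=O
Why: Ozonolysis cleaves the electron-rich 1,1-disubstituted alkene much faster than the silylalkyne, and no other alkene is present at this stage; neutral reduction of the ozonide leaves the α-stereocentre C2′ untouched.

Step 6
Reactants: 17 C2′ acetyl keto ester; 18 prenyl bromide (1-bromo-3-methylbut-2-ene)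
Product: 20 C2′ 5-methylhex-4-enoyl keto ester, via lithium methyl enolate 19 (not isolated)
Conditions: LiN(iPr)2 (1.05 equiv), THF, −78 °C; 18, DMPU, −78 → −20 °C
Reagents that add atoms: none
Why: With C10 quaternary the C1 ketone cannot enolise, so the amide base deprotonates the methyl ketone kinetically at CH3 rather than at the C2′ methine or the hindered, less acidic C4–H of the ester; the primary enolate is alkylated by the allylic bromide (enolate alkylation) without touching C2′.

Step 7
Reactants: 20 C2′ 5-methylhex-4-enoyl keto ester
Product: 21 C2′ 6-methylhepta-1,5-dien-2-yl keto ester (saturated endo ester on C4)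
Conditions: Zn, CH2Br2, TiCl4, THF, 0 °C; then 20, CH2Cl2, 25 °C
Reagents that add atoms: dibromomethane, BrCBr
Why: Takai–Lombardo methylenation is non-basic, so the α-stereocentre C2′ is not epimerised; the side-chain ketone reacts, whereas the C1 ketone (between quaternary C10 and a bridgehead) and the ester are inert.

Step 8
Reactants: 21 C2′ 6-methylhepta-1,5-dien-2-yl keto ester
Product: 25 C3=C4 unsaturated ester (CO2Me on C4), via lithium ester enolate 22 (not isolated), via C4 phenylselenide 23 (not isolated), via selenoxide 24 (not isolated)
Conditions: LiN(iPr)2, THF, −78 → −40 °C; PhSeBr, −78 °C; then H2O2 (30%), pyridine, CH2Cl2, 0 → 25 °C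
Reagents that add atoms: none
Why: C4–H is the only acidic C–H left, so one ester enolate forms and is selenenylated; selenoxide syn-elimination can only run towards C3 because C5 is quaternary, which places the double bond at C3=C4. Pyridine and low temperature limit epoxidation of the side-chain alkenes.

Step 9
Reactants: 25 C3=C4 unsaturated ester
Product: 26 diol (CH2OH on C4; C1 carbinol with OH syn to the C1′–C2′ bridge expected)
Conditions: i-Bu2AlH (excess), CH2Cl2, −78 → 0 °C
Reagents that add atoms: none
Why: i-Bu2AlH reduces the conjugated ester 1,2 to the allylic alcohol and also the hindered C1 ketone (hydride from the side of the C3=C4 bridge); this is accepted because C1 is re-oxidised in step 11, and if the ketone should survive here it is reduced in step 10 with the same result.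

Step 10
Reactants: 26 diol
Product: 29 C4-methyl terminal alkyne alcohol (C10 prop-2-ynyl; C1 carbinol), via allylic mesylate 27 (not isolated), via silylalkyne 28 (not isolated)
Conditions: MsCl, Et3N, CH2Cl2, −20 °C; LiBHEt3, THF, 0 °C; then K2CO3, MeOH, 25 °C
Reagents that add atoms: none
Why: The primary allylic alcohol is sulfonylated in preference to the hindered secondary C1 carbinol, and hydride displaces the mesylate at the primary carbon (SN2; C3 is shielded by the bridgehead, so no transposition is expected), turning the former ester carbon into the C4 methyl. Methanolic carbonate then cleaves the C(sp)–Si bond.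

Step 11
Reactants: 29 C4-methyl terminal alkyne alcohol
Product: 30 terminal alkyne ketone (C1 ketone restored)
Conditions: Dess–Martin periodinane, NaHCO3, CH2Cl2, 25 °C
Reagents that add atoms: none
Why: Periodinane oxidation returns the non-enolisable C1 ketone before C7 becomes an aldehyde; a C1 hydroxyl would otherwise trap that aldehyde as a six-membered lactol.

Step 12
Reactants: 30 terminal alkyne ketone
Product: 32 C7 aldehyde (3-oxopropyl on C10), via alkenylborane 31 (not isolated)
Conditions: (c-C6H11)2BH (from BH3·SMe2 and cyclohexene), THF, 0 °C; then H2O2, NaHCO3 aq., 0 → 25 °C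
Reagents that add atoms: hydrogen peroxide, OO
Why: The hindered dialkylborane adds once to the terminal alkyne with boron on the terminal carbon (anti-Markovnikov hydroboration), faster than to the 1,1-di- and trisubstituted alkenes or the hindered ketone; buffered oxidation gives the enol and hence the aldehyde.

Step 13
Reactants: 32 C7 aldehyde; 8 methyl acrylate
Product: 33 Morita–Baylis–Hillman adduct (methyl 3-hydroxy-2-methylidenepentanoate chain on C10; carbinol epimers)
Conditions: 8 (excess), DABCO, MeOH (cat.), 25 °C
Reagents that add atoms: none
Why: Morita–Baylis–Hillman reaction: the amine–acrylate zwitterion adds to the unhindered aliphatic aldehyde, the C1 ketone being too hindered to compete; the new carbinol centre is erased in step 14.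

Step 14
Reactants: 33 Morita–Baylis–Hillman adduct
Product: 34 (Z)-2-(bromomethyl)pent-2-enoate (chain on C10; C8 cis to CH2Br)
Conditions: N-bromosuccinimide, Me2S, CH2Cl2, 0 → 25 °C
Reagents that add atoms: N-bromosuccinimide, O=C1CCC(=O)N1Br
Why: The bromodimethylsulfonium reagent (Corey–Kim type) activates the allylic alcohol and bromide enters SN2′ with transposition, giving the more stable (Z)-bromide; the isolated alkenes are not attacked at this temperature.

Step 15
Reactants: 34 (Z)-2-(bromomethyl)pent-2-enoate
Product: 36 C6 primary alcohol (CH2OH on C5), via bromomethyl ether 35 (not isolated)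
Conditions: Me2BBr, CH2Cl2, −78 °C; then NaHCO3 aq., THF, 25 °C
Reagents that add atoms: none
Why: The boron bromide cleaves the methoxymethyl acetal at −78 °C to the bromomethyl ether, which hydrolyses on bicarbonate work-up; the allylic bromide, the enoate and the acid-sensitive 1,5-diene should survive these conditions.

Step 16
Reactants: 36 C6 primary alcohol
Product: 37 C6 aldehyde (CHO on C5)
Conditions: Dess–Martin periodinane, NaHCO3, CH2Cl2, 0 → 25 °C
Reagents that add atoms: none
Why: Buffered periodinane oxidation of the neopentyl alcohol gives the non-enolisable aldehyde without disturbing the allylic bromide.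

Step 17
Reactants: 37 C6 aldehyde
Product: 40 cis-fused α-methylene lactone (ring B closed; O6 axial and syn to the C10 methyl; C7–C11 equatorial), via allylchromium dichloride 38 (not isolated), via chromium alkoxide 39 (not isolated)
Conditions: CrCl2, THF, 25 °C (high dilution); aq. NH4Cl
Reagents that add atoms: none
Why: Divalent chromium inserts into the allylic C–Br bond, and the 2-(methoxycarbonyl)allylchromium adds through its γ-carbon C7 to the aldehyde only (intramolecular Barbier-type allylation, Dreiding–Schmidt lactone annulation); the alkoxide then closes the lactone. The closed Zimmerman–Traxler transition state from the (Z)-allylmetal gives O6 and C11 cis, and the chair of the forming ring B keeps C11 equatorial (axial would clash with C1′H2), so O6 is axial: C6 and C7 as in the target.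

Step 18
Reactants: 40 cis-fused α-methylene lactone
Product: 43 target keto lactone, via silyl ketene acetal 41 (not isolated), via C11 epimer 42 (not isolated)
Conditions: [(Ph3P)CuH]6 (5 mol %), PhMe2SiH, toluene, 25 °C; then t-BuOH, KOt-Bu (30 mol %), THF, 25 °C
Reagents that add atoms: none
Why: Copper hydride catalysis delivers hydride 1,4 to the exocyclic enoate only (isolated alkenes and the hindered ketone are inert), giving the silyl ketene acetal. Alkoxide cleaves it, and reversible deprotonation at C11, the only acidic C–H, should settle the methyl on the convex face trans to C8, which is the target configuration.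

Compound list

1 | (R)-carvone | CC1=CC[C@H](CC1=O)C(C)=C | starting material
2 | tributyl[(methoxymethoxy)methyl]stannane | CCCC[Sn](CCCC)(CCCC)COCOC | starting material
3 | (methoxymethoxy)methyllithium | [Li]COCOC | intermediate
4 | (5R)-1-[(methoxymethoxy)methyl]-2-methyl-5-(prop-1-en-2-yl)cyclohex-2-en-1-ol (C1 epimers) | CC1=CC[C@H](CC1(O)COCOC)C(C)=C | intermediate
5 | tertiary chlorochromate ester of 4 | CC1=CC[C@H](CC1(COCOC)O[Cr](=O)(=O)Cl)C(C)=C | intermediate
6 | transposed secondary allylic chlorochromate ester | CC(=C)[C@H]1CC(COCOC)=C(C)C(O[Cr](=O)(=O)Cl)C1 | intermediate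
7 | (5S)-3-[(methoxymethoxy)methyl]-2-methyl-5-(prop-1-en-2-yl)cyclohex-2-en-1-one | CC(=C)[C@H]1CC(COCOC)=C(C)C(=O)C1 | intermediate
8 | methyl acrylate | C=CC(=O)OC | starting material
9 | lithium cross-conjugated dienolate of 7 | CC(=C)[C@H]1CC(COCOC)=C(C)C(O[Li])=C1 | intermediate
10 | mono-Michael adduct, lithium ester enolate (chain on C2 trans to isopropenyl) | CC(=C)[C@H]1CC(COCOC)=C(C)C(=O)[C@@H]1CC=C(OC)O[Li] | intermediate
11 | lithium C1=C10 enolate of the bicyclic keto ester | CC(=C)[C@H]1C[C@]2(COCOC)[C@@H](C(=O)OC)C[C@H]1C(O[Li])=C2C | intermediate
12 | bicyclo[2.2.2]octan-1-one endo ester (C4 CO2Me endo, C5 CH2OMOM, C2′ isopropenyl anti to the C3–C4 bridge; C10–H epimer with H facing the ester drawn) | CC(=C)[C@H]1C[C@]2(COCOC)[C@@H](C(=O)OC)C[C@H]1C(=O)[C@@H]2C | intermediate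
13 | 3-bromo-1-(trimethylsilyl)prop-1-yne | C[Si](C)(C)C#CCBr | starting material
14 | potassium C1=C10 enolate of 12 | CC(=C)[C@H]1C[C@]2(COCOC)[C@@H](C(=O)OC)C[C@H]1C(O[K])=C2C | intermediate
15 | C10-[3-(trimethylsilyl)prop-2-yn-1-yl] keto ester (chain syn to the C1′–C2′ bridge) | CC(=C)[C@H]1C[C@]2(COCOC)[C@@H](C(=O)OC)C[C@H]1C(=O)[C@]2(C)CC#C[Si](C)(C)C | intermediate
16 | secondary ozonide (1,2,4-trioxolane) of the isopropenyl group | CC3(OOCO3)[C@H]1C[C@]2(COCOC)[C@@H](C(=O)OC)C[C@H]1C(=O)[C@]2(C)CC#C[Si](C)(C)C | intermediate
17 | C2′ acetyl keto ester | CC(=O)[C@H]1C[C@]2(COCOC)[C@@H](C(=O)OC)C[C@H]1C(=O)[C@]2(C)CC#C[Si](C)(C)C | intermediate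
18 | prenyl bromide | CC(C)=CCBr | starting material
19 | lithium enolate of the methyl ketone (terminal) | C=C(O[Li])[C@H]1C[C@]2(COCOC)[C@@H](C(=O)OC)C[C@H]1C(=O)[C@]2(C)CC#C[Si](C)(C)C | intermediate
20 | C2′ 5-methylhex-4-enoyl keto ester | CC(C)=CCCC(=O)[C@H]1C[C@]2(COCOC)[C@@H](C(=O)OC)C[C@H]1C(=O)[C@]2(C)CC#C[Si](C)(C)C | intermediate
21 | C2′ 6-methylhepta-1,5-dien-2-yl keto ester | C=C(CCC=C(C)C)[C@H]1C[C@]2(COCOC)[C@@H](C(=O)OC)C[C@H]1C(=O)[C@]2(C)CC#C[Si](C)(C)C | intermediate
22 | lithium ester enolate at C4 | C=C(CCC=C(C)C)[C@H]1C[C@]2(COCOC)C(=C(OC)O[Li])C[C@H]1C(=O)[C@]2(C)CC#C[Si](C)(C)C | intermediate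
23 | C4 phenylselanyl ester (Se away from the C1–C10 bridge expected) | C=C(CCC=C(C)C)[C@H]1C[C@]2(COCOC)[C@@]([Se]c3ccccc3)(C(=O)OC)C[C@H]1C(=O)[C@]2(C)CC#C[Si](C)(C)C | intermediate
24 | selenoxide of 23 | C=C(CCC=C(C)C)[C@H]1C[C@]2(COCOC)[C@@]([Se](=O)c3ccccc3)(C(=O)OC)C[C@H]1C(=O)[C@]2(C)CC#C[Si](C)(C)C | intermediate
25 | C3=C4 unsaturated ester | C=C(CCC=C(C)C)[C@H]1C[C@]2(COCOC)C(C(=O)OC)=C[C@H]1C(=O)[C@]2(C)CC#C[Si](C)(C)C | intermediate
26 | diol (C4 CH2OH, C1 OH) | C=C(CCC=C(C)C)[C@H]1C[C@]2(COCOC)C(CO)=C[C@H]1[C@H](O)[C@]2(C)CC#C[Si](C)(C)C | intermediate
27 | allylic mesylate | C=C(CCC=C(C)C)[C@H]1C[C@]2(COCOC)C(COS(C)(=O)=O)=C[C@H]1[C@H](O)[C@]2(C)CC#C[Si](C)(C)C | intermediate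
28 | C4-methyl silylalkyne alcohol | C=C(CCC=C(C)C)[C@H]1C[C@]2(COCOC)C(C)=C[C@H]1[C@H](O)[C@]2(C)CC#C[Si](C)(C)C | intermediate
29 | C4-methyl terminal alkyne alcohol | C=C(CCC=C(C)C)[C@H]1C[C@]2(COCOC)C(C)=C[C@H]1[C@H](O)[C@]2(C)CC#C | intermediate
30 | terminal alkyne ketone | C=C(CCC=C(C)C)[C@H]1C[C@]2(COCOC)C(C)=C[C@H]1C(=O)[C@]2(C)CC#C | intermediate
31 | (E)-alkenyl(dicyclohexyl)borane | C=C(CCC=C(C)C)[C@H]1C[C@]2(COCOC)C(C)=C[C@H]1C(=O)[C@]2(C)C/C=C/B(C3CCCCC3)C3CCCCC3 | intermediate
32 | C7 aldehyde (3-oxopropyl on C10) | C=C(CCC=C(C)C)[C@H]1C[C@]2(COCOC)C(C)=C[C@H]1C(=O)[C@]2(C)CCC=O | intermediate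
33 | Morita–Baylis–Hillman adduct (carbinol epimers) | C=C(CCC=C(C)C)[C@H]1C[C@]2(COCOC)C(C)=C[C@H]1C(=O)[C@]2(C)CCC(O)C(=C)C(=O)OC | intermediate
34 | (Z)-2-(bromomethyl)pent-2-enoate | C=C(CCC=C(C)C)[C@H]1C[C@]2(COCOC)C(C)=C[C@H]1C(=O)[C@]2(C)CC/C=C(\CBr)C(=O)OC | intermediate
35 | C6 bromomethyl ether | C=C(CCC=C(C)C)[C@H]1C[C@]2(COCBr)C(C)=C[C@H]1C(=O)[C@]2(C)CC/C=C(\CBr)C(=O)OC | intermediate
36 | C6 primary alcohol | C=C(CCC=C(C)C)[C@H]1C[C@]2(CO)C(C)=C[C@H]1C(=O)[C@]2(C)CC/C=C(\CBr)C(=O)OC | intermediate
37 | C6 aldehyde | C=C(CCC=C(C)C)[C@H]1C[C@]2(C=O)C(C)=C[C@H]1C(=O)[C@]2(C)CC/C=C(\CBr)C(=O)OC | intermediate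
38 | allylchromium dichloride | C=C(CCC=C(C)C)[C@H]1C[C@]2(C=O)C(C)=C[C@H]1C(=O)[C@]2(C)CC/C=C(\C[Cr](Cl)Cl)C(=O)OC | intermediate
39 | chromium alkoxide of the cis hydroxy ester | C=C(CCC=C(C)C)[C@H]1C[C@]23C(C)=C[C@H]1C(=O)[C@]2(C)CC[C@@H](C(=C)C(=O)OC)[C@H]3O[Cr](Cl)Cl | intermediate
40 | cis-fused α-methylene lactone | C=C(CCC=C(C)C)[C@H]1C[C@]23C(C)=C[C@H]1C(=O)[C@]2(C)CC[C@H]1C(=C)C(=O)O[C@H]13 | intermediate
41 | O-(dimethylphenylsilyl) ketene acetal | C=C(CCC=C(C)C)[C@H]1C[C@]23C(C)=C[C@H]1C(=O)[C@]2(C)CC[C@H]1C(C)=C(O[Si](C)(C)c4ccccc4)O[C@H]13 | intermediate
42 | C11 epimer of the target (methyl on the concave face) | C=C(CCC=C(C)C)[C@H]1C[C@]23C(C)=C[C@H]1C(=O)[C@]2(C)CC[C@H]1[C@@H](C)C(=O)O[C@H]13 | intermediate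
43 | target keto lactone | C=C(CCC=C(C)C)[C@H]1C[C@]23C(C)=C[C@H]1C(=O)[C@]2(C)CC[C@H]1[C@H](C)C(=O)O[C@H]13 | target

Total step count: 18. Longest linear sequence: 18 steps (1 → 43); 2, 8, 13 and 18 enter as purchased reagents.

Least certain steps

Step 3 (key step). The most likely failure is an incomplete second Michael addition onto the fully substituted C5: arrest at the mono-adduct, acrylate oligomerisation, or competing γ-deprotonation, because the acceptor carbon is β,β-disubstituted. The fallback sets out from 7 and returns at 12. Kinetic enolisation and silylation (LiN(iPr)2, t-BuMe2SiCl, THF/HMPA, −78 °C) should give the 2-silyloxy diene F1. A thermal Diels–Alder reaction with 8 (toluene, 110 °C, or Et2AlCl at −40 °C) should give the bicyclic silyl enol ether F2 with the same anti and endo sense. Desilylation (Bu4NF, AcOH, THF, 0 °C) should then give 12.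

Step 4. The risks are poor facial discrimination at C10, or O-alkylation and low conversion, because the tetrasubstituted enolate is hindered on both faces (ester on one side, C1′–H and the C2′ substituent on the other). The fallback sets out from 12 and returns at 15. The trimethylsilyl enol ether F3 (Me3SiOTf, Et3N) is alkylated in a Nicholas reaction with [Co2(CO)6(Me3SiC≡CCH2OMe)] and BF3·OEt2 at −78 °C to give the hexacarbonyldicobalt complex F4. Oxidative decomplexation with (NH4)2Ce(NO3)6 in acetone at 0 °C releases 15. The bulkier cationic electrophile cannot O-alkylate productively and should feel the endo ester more strongly.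

Step 12. The risk is competing hydroboration of the side-chain 1,1-disubstituted alkene or double addition to the alkyne, since the borane discriminates only by rate. The fallback sets out from 30 and returns at 32: ruthenium-catalysed anti-Markovnikov hydration of the terminal alkyne ([CpRu(MeCN)3]PF6, 5,5′-bis(trifluoromethyl)-2,2′-bipyridine, NMP/H2O, 25 °C), to which alkenes are inert. It makes no new compound (entered as F0).

Step 17. The risk is loss of control at C6: the aldehyde oxygen may take the less hindered equatorial position through an open transition state, giving a trans hydroxy ester that cannot lactonise to 40. The fallback sets out from 37 and returns at 40. The C6-epimeric hydroxy ester F5 from the cyclisation is oxidised (Dess–Martin periodinane) to the C6 ketone F6, in which C7, now α to the ketone, settles equatorial. Luche reduction (NaBH4, CeCl3·7H2O, MeOH, −78 °C) should deliver hydride from the equatorial direction, since axial attack is blocked by the C10 methyl, and the axial alkoxide lactonises to 40.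

Further compounds

F1 | step 3 | (5S)-1-(tert-butyldimethylsilyloxy)-3-[(methoxymethoxy)methyl]-2-methyl-5-(prop-1-en-2-yl)cyclohexa-1(6),2-diene (2-silyloxy diene) | CC(=C)[C@H]1CC(COCOC)=C(C)C(O[Si](C)(C)C(C)(C)C)=C1
F2 | step 3 | tert-butyldimethylsilyl enol ether (C1=C10) of 12 | CC(=C)[C@H]1C[C@]2(COCOC)[C@@H](C(=O)OC)C[C@H]1C(O[Si](C)(C)C(C)(C)C)=C2C
F3 | step 4 | trimethylsilyl enol ether (C1=C10) of 12 | CC(=C)[C@H]1C[C@]2(COCOC)[C@@H](C(=O)OC)C[C@H]1C(O[Si](C)(C)C)=C2C
F4 | step 4 | hexacarbonyldicobalt complex of the alkyne of 15 | CC(=C)[C@H]1C[C@]2(COCOC)[C@@H](C(=O)OC)C[C@H]1C(=O)[C@]2(C)CC34[Co-3]5(C#[O+])(C#[O+])(C#[O+])[Co-3]3(C#[O+])(C#[O+])(C#[O+])C45[Si](C)(C)C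
F0 | step 12 | none | none
F5 | step 17 | C6-epimeric (trans) hydroxy ester, ring B closed | C=C(CCC=C(C)C)[C@H]1C[C@]23C(C)=C[C@H]1C(=O)[C@]2(C)CC[C@@H](C(=C)C(=O)OC)[C@@H]3O
F6 | step 17 | C6 ketone with equatorial C7 acrylate unit | C=C(CCC=C(C)C)[C@H]1C[C@]23C(C)=C[C@H]1C(=O)[C@]2(C)CC[C@@H](C(=C)C(=O)OC)C3=O
A1 | alternative 1 | C6 bromoacetal (2-bromo-1-ethoxypropyl ether) of the ring B cyclohexenol, dioxolane-protected | CC1(OCCO1)[C@H]2C[C@]34C(C)=C[C@H]2C(=O)[C@]3(C)CC=C[C@H]4OC(OCC)C(C)Br
A2 | alternative 1 | cis-fused ethyl lactol ether | CC1(OCCO1)[C@H]2C[C@]34C(C)=C[C@H]2C(=O)[C@]3(C)CC[C@H]5[C@H](C)[C@H](OCC)O[C@@H]45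
A3 | alternative 2 | 1-(cyclohexa-2,4-dienyl)ethyl (E)-7-methylocta-2,6-dienoate (trienyl ester) | C[C@@H](OC(=O)/C=C/CCC=C(C)C)[C@H]1CC(COCOC)=C(C)C=C1
A4 | alternative 2 | lactone-bridged bicyclo[2.2.2]octene | C[C@H]1OC(=O)[C@@H]2[C@@H](CCC=C(C)C)[C@]3(COCOC)C[C@H]1[C@H]2C=C3C
A5 | alternative 3 | C6 phenyl selenoester with (E)-2-methylpent-2-enoate chain on C10 | CC1(OCCO1)[C@H]2C[C@]3(C(=O)[Se]c5ccccc5)C(C)=C[C@H]2C(=O)[C@]3(C)CC/C=C(\C)C(=O)OC
A6 | alternative 3 | tricyclic diketone ester | CC1(OCCO1)[C@H]2C[C@]34C(C)=C[C@H]2C(=O)[C@]3(C)CC[C@@H]([C@H](C)C(=O)OC)C4=O
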